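If the red flask is run again, the figure to watch is the return, here 0.523 in the grey flask: c(target) at the last reading per unit of the smaller charge.

| flask | starting material | partner | time |
|---|---|---|---|
| blue | 0.400 M | 0.400 M |  |
| green | 0.200 M | 0.200 M |  |
| ochre | 0.400 M | 1.20 M |  |
| grey | 0.800 M | 0.400 M |  |
| red | 1.20 M | 0.200 M | 14 min |

| run | time / min | [target] / M |
|---|---|---|
| blue run | 1.8 | 0.0770 |
| blue run | 3.5 | 0.1097 |
| blue run | 5.2 | 0.1239 |
| blue run | 7.0 | 0.1368 |
| blue run | 8.8 | 0.1437 |
| blue run | 10 | 0.1491 |
| blue run | 12 | 0.1545 |
| blue run | 14 | 0.1573 |
| green run | 1.8 | 0.0251 |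
| green run | 3.5 | 0.0408 |
| green run | 5.2 | 0.0514 |
| green run | 7.0 | 0.0589 |
| green run | 8.8 | 0.0623 |
| green run | 10 | 0.0659 |
| green run | 12 | 0.0692 |
| green run | 14 | 0.0710 |
| ochre run | 1.8 | 0.1385 |
| ochre run | 3.5 | 0.1775 |
| ochre run | 5.2 | 0.1907 |
| ochre run | 7.0 | 0.1974 |
| ochre run | 8.8 | 0.2004 |
| ochre run | 10 | 0.1984 |
| ochre run | 12 | 0.2004 |
| ochre run | 14 | 0.1995 |
| grey run | 1.8 | 0.1235 |
| grey run | 3.5 | 0.1616 |
| grey run | 5.2 | 0.1803 |
| grey run | 7.0 | 0.1928 |
| grey run | 8.8 | 0.1996 |
| grey run | 10 | 0.2040 |
| grey run | 12 | 0.2077 |
| grey run | 14 | 0.2091 |

(each reading ± 0.001 M)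

* how the opening rate goes with [starting material] round the charge of the blue run: the exponent of the rate at two percent of starting material gone to target (one fixed amount of target, the same in the runs compared)
* how the opening rate goes with [partner] round the charge of the blue run: the exponent of the rate at two percent of starting material gone to target
* target in the red run at 14 min, as a share of the starting material charged

- Overall: starting material + partner -> target.
- Constant volume, constant temperature.
- A reading of a species includes what of it is bound.
- "The second partner" is partner.
- An order is taken over about fifteen percent of the charge, up and down.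

1. Blue is the base, with equal charges and a return of 0.393.

2. Raising c(starting material) from 0.400 M to 0.800 M leaves partner as the limiting reagent, so by hand the ceiling stays at 0.400 M and partner should simply go faster. Grey does this: its return of 0.523 is higher than blue's, and its readings are still rising slowly.

3. Raising c(partner) from 0.400 M to 1.20 M makes starting material the smaller charge, so by hand the ceiling is 0.400 M. Ochre's readings lie flat from 8.8 min at a return of 0.499, which is close to grey's although the smaller charge is now the other reactant.

4. Lowering both charges to 0.200 M gives green a return of 0.355, lower than blue's, with the readings still rising.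

5. Red holds more starting material than grey, and partner is its smaller charge. My own reckoning therefore carries grey's return over as an estimate: 0.105 M of target, or 8.71% of the starting material charged.

6. The forecast reads the stalls as “a dying catalyst, with loss both per turnover and over time”. It gives 13.5% (12% to 15.5%), higher than my figure, with orders of 0.95 in starting material and 0.95 in partner.

The flask gives 1.0, 0.80 and 9.37%.

    starting material + partner → target (0.6540 M⁻¹ min⁻¹)
    starting material + partner → side product (0.4998 M⁻¹ min⁻¹)
    2 starting material → homo dimer (0.2124 M⁻¹ min⁻¹)
    2 partner ⇌ idle reagent dimer, settled at all times (0.9440 M⁻¹)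

Red's 9.37% is a return of 0.562, above the carried 0.523. Carried to ochre, 0.523 gives 0.209 M of target, and in ochre the target made comes to half of the charge at 12.0 min. The flask's partner order of 0.80 lies below the forecast's 0.95 because two partner park as idle reagent dimer; the simulated run without that parking has an order of 1.1.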